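The cyclohexene (C5–C10, spiro[4.5]decane numbering) carries a Morita–Baylis–Hillman array: the carbinol C9 sits next to the ester-bearing alkene C7=C8. The route therefore disconnects C8–C9 and closes this ring last by a phosphine-mediated intramolecular Morita–Baylis–Hillman reaction, which should form the ring, the C9 stereocentre and the unprotected hydroxy enoate in one operation. Its precursor is a cyclopentane whose quaternary carbon C5 bears a formylmethyl arm and a 3-(methoxycarbonyl)allyl arm. The iridoid nepetalactone supplies the contiguous stereocentres C1, C4 and the side-chain methine; C5 is set by α-allylation of the derived lactol, and the two arms are then differentiated by homologation and alkene cleavage.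

Key step: step 10

Assumption: (4aS,7S,7aR)-nepetalactone, the main iridoid of commercial catnip oil and a catalogue compound, is taken as the purchasable chiral starting material; target locants follow spiro[4.5]decane numbering (C5 spiro carbon, C8 ester-bearing carbon, C9 carbinol carbon).

Step 1
Reactants: 1 (4aS,7S,7aR)-nepetalactone
Product: 2 (4S,4aR,7S,7aR)-dihydronepetalactone
Conditions: H2 (3 bar), Pd/SrCO3 (5 wt% Pd), EtOAc, 25 °C
Reagents that add atoms: none
Why: Catalytic syn-hydrogenation of the enol-lactone double bond from the convex face of the cis-fused bicycle (the face of the two ring-fusion hydrogens) should set lactone C4 as S, which becomes the side-chain methine of the target.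

Step 2
Reactants: 2 (4S,4aR,7S,7aR)-dihydronepetalactone
Product: 3 (4S,4aR,7S,7aR)-4,7-dimethyloctahydrocyclopenta[c]pyran-1-ol (lactol)
Conditions: i-Bu2AlH (1.1 equiv), CH2Cl2, −78 °C; aq. potassium sodium tartrate work-up
Reagents that add atoms: none
Why: Partial reduction of a δ-lactone by i-Bu2AlH at −78 °C stops at the aluminium hemiacetal and gives the lactol on hydrolysis without touching a stereocentre.

Step 3
Reactants: 3 (4S,4aR,7S,7aR)-4,7-dimethyloctahydrocyclopenta[c]pyran-1-ol
Product: 4 (4S,4aR,7S,7aR)-4,7-dimethyl-7a-(prop-2-en-1-yl)octahydrocyclopenta[c]pyran-1-ol (cis-fused lactol)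
Conditions: allyl alcohol (2 equiv), Pd(PPh3)4 (5 mol%), benzhydrylamine (40 mol%), diphenyl phosphate (5 mol%), 5 Å molecular sieves, toluene, 40 °C; then 1 M aq. HCl/THF work-up
Reagents that add atoms: allyl alcohol C=CCO
Why: Tsuji–Trost α-allylation of an α-branched aldehyde under combined primary-amine, Brønsted-acid and palladium catalysis, the lactol serving as latent aldehyde: the π-allylpalladium electrophile should attack the exocyclic enamine carbon anti to the bulkier neighbour carrying the 1-hydroxypropan-2-yl group and syn to the ring methyl, which sets the quaternary centre and lets the product close again to the cis-fused lactol.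

Step 4
Reactants: 4 (4S,4aR,7S,7aR)-4,7-dimethyl-7a-(prop-2-en-1-yl)octahydrocyclopenta[c]pyran-1-ol
Product: 5 (2S)-2-[(1R,2R,3S)-2-(2-methoxyethenyl)-3-methyl-2-(prop-2-en-1-yl)cyclopentyl]propan-1-ol (E/Z mixture)
Conditions: Ph3P(CH2OMe)Cl (3.5 equiv), KOt-Bu (3.3 equiv), THF, 0 → 45 °C
Reagents that add atoms: (methoxymethyl)triphenylphosphonium chloride COC[P+](c1ccccc1)(c1ccccc1)c1ccccc1.[Cl-]
Why: Wittig methoxymethylenation of the open hydroxy-aldehyde tautomer of the lactol (excess ylide absorbs the hydroxyl proton) should add the one carbon needed by the future enoate arm as an enol ether and free the primary alcohol.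

Step 5
Reactants: 5 (2S)-2-[(1R,2R,3S)-2-(2-methoxyethenyl)-3-methyl-2-(prop-2-en-1-yl)cyclopentyl]propan-1-ol
Product: 6 (1R,2R,3S)-1-[(2S)-1-iodopropan-2-yl]-2-(2-methoxyethenyl)-3-methyl-2-(prop-2-en-1-yl)cyclopentane
Conditions: PPh3, imidazole, I2 (premixed), CH2Cl2, 0 °C
Reagents that add atoms: iodine II
Why: Appel iodination of the primary alcohol under imidazole buffering, conditions that the enol ether and the terminal alkene should survive.

Step 6
Reactants: 7 3-methylbutan-2-one
Product: 8 3-methylbutan-2-one N,N-dimethylhydrazone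
Conditions: Me2NNH2 (1.5 equiv), AcOH (cat.), EtOH, 78 °C
Reagents that add atoms: 1,1-dimethylhydrazine CN(C)N
Why: Acid-catalysed condensation of a ketone with 1,1-dimethylhydrazine gives the N,N-dimethylhydrazone needed for regioselective aza-enolate formation.

Step 7
Reactants: 6 (1R,2R,3S)-1-[(2S)-1-iodopropan-2-yl]-2-(2-methoxyethenyl)-3-methyl-2-(prop-2-en-1-yl)cyclopentane; 8 3-methylbutan-2-one N,N-dimethylhydrazone
Product: 11 2-[(1R,2S,5R)-2-methyl-5-[(2R)-6-methyl-5-oxoheptan-2-yl]-1-(prop-2-en-1-yl)cyclopentyl]acetaldehyde, via lithiated hydrazone 9 (not isolated), via alkylated hydrazone 10 (not isolated)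
Conditions: 8, LiN(i-Pr)2, THF, 0 °C; then 6, −78 → 23 °C; then 1 M aq. HCl, THF, 23 °C
Reagents that add atoms: water O
Why: Corey–Enders hydrazone alkylation: kinetic lithiation at the methyl group gives the aza-enolate, SN2 displacement of the primary iodide forms the side-chain C–C bond, and aqueous acid hydrolyses the hydrazone to the isopropyl ketone and the enol ether to the homologated aldehyde, with no stereocentre α to a carbonyl put at risk.

Step 8
Reactants: 11 2-[(1R,2S,5R)-2-methyl-5-[(2R)-6-methyl-5-oxoheptan-2-yl]-1-(prop-2-en-1-yl)cyclopentyl]acetaldehyde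
Product: 12 methyl (2E)-4-[(1R,2S,5R)-2-methyl-5-[(2R)-6-methyl-5-oxoheptan-2-yl]-1-(prop-2-en-1-yl)cyclopentyl]but-2-enoate
Conditions: Ph3P=CHCO2Me (1.3 equiv), CH2Cl2, 23 °C
Reagents that add atoms: methyl (triphenylphosphoranylidene)acetate COC(=O)C=P(c1ccccc1)(c1ccccc1)c1ccccc1
Why: Wittig olefination with a stabilised ylide reacts only with the aldehyde (the hindered ketone is inert) and should give the E-enoate.

Step 9
Reactants: 12 methyl (2E)-4-[(1R,2S,5R)-2-methyl-5-[(2R)-6-methyl-5-oxoheptan-2-yl]-1-(prop-2-en-1-yl)cyclopentyl]but-2-enoate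
Product: 14 methyl (2E)-4-[(1S,2S,5R)-2-methyl-5-[(2R)-6-methyl-5-oxoheptan-2-yl]-1-(2-oxoethyl)cyclopentyl]but-2-enoate, via diol 13 (not isolated)
Conditions: OsO4 (2 mol%), NaIO4 (4 equiv), 2,6-lutidine (2 equiv), 1,4-dioxane/H2O (3:1), 23 °C
Reagents that add atoms: osmium tetroxide O=[Os](=O)(=O)=O; sodium periodate [Na+].[O-]I(=O)(=O)=O
Why: Lemieux–Johnson oxidation: OsO4 dihydroxylates the electron-rich terminal alkene in preference to the electron-poor enoate and NaIO4 cleaves the diol to the aldehyde.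

Step 10
Reactants: 14 methyl (2E)-4-[(1S,2S,5R)-2-methyl-5-[(2R)-6-methyl-5-oxoheptan-2-yl]-1-(2-oxoethyl)cyclopentyl]but-2-enoate
Product: 15 methyl (1S,4R,5S,9S)-9-hydroxy-1-methyl-4-[(2R)-6-methyl-5-oxoheptan-2-yl]spiro[4.5]dec-7-ene-8-carboxylate (CNP0116894.1)
Conditions: PBu3 (0.5 equiv), t-BuOH/THF (1:1), 23 °C
Reagents that add atoms: none
Why: PBu3 adds reversibly to the enoate β-carbon (C7) to give a phosphonium ester enolate whose α-carbon (C8) attacks the tethered formyl carbon (C9), and proton transfer followed by E1cB loss of PBu3 restores the C7=C8 double bond next to the new carbinol. The closest known reaction type is the phosphine-mediated intramolecular Morita–Baylis–Hillman cyclisation of 7-oxohept-2-enoates to 6-hydroxycyclohex-1-ene-1-carboxylates. The cyclohexene closes by a 6-(enolexo)-exo-trig aldol addition that forms the C8–C9 bond. The new stereocentre C9 should be set in a chair-like transition state in which the cyclopentane carbon with the small methyl group (C1) is axial on C5, the carbon with the bulky oxoheptyl chain (C4) is equatorial and the formyl oxygen is pseudo-equatorial, away from the syn-axial C1 and its methyl group, which places the hydroxyl cis to C4 (9S). The step needs chemoselectivity for the aldehyde and this facial selectivity: the isopropyl ketone is hindered and could only close a nine-membered ring, and the unequal ring arms of the spiro carbon C5 fix the chair.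

Compound list
1 | (4aS,7S,7aR)-nepetalactone [(4aS,7S,7aR)-4,7-dimethyl-5,6,7,7a-tetrahydrocyclopenta[c]pyran-1(4aH)-one] | O=C1[C@H]2[C@@H](C(C)=CO1)CC[C@@H]2C | starting material
2 | (4S,4aR,7S,7aR)-dihydronepetalactone [4,7-dimethylhexahydrocyclopenta[c]pyran-1(3H)-one] | O=C1[C@H]2[C@@H]([C@H](C)CO1)CC[C@@H]2C | intermediate
3 | (4S,4aR,7S,7aR)-4,7-dimethyloctahydrocyclopenta[c]pyran-1-ol (lactol, anomeric mixture) | OC1[C@H]2[C@@H]([C@H](C)CO1)CC[C@@H]2C | intermediate
4 | (4S,4aR,7S,7aR)-4,7-dimethyl-7a-(prop-2-en-1-yl)octahydrocyclopenta[c]pyran-1-ol (cis-fused lactol, anomeric mixture) | OC1[C@@]2(CC=C)[C@@H]([C@H](C)CO1)CC[C@@H]2C | intermediate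
5 | (2S)-2-[(1R,2R,3S)-2-(2-methoxyethenyl)-3-methyl-2-(prop-2-en-1-yl)cyclopentyl]propan-1-ol (E/Z mixture) | COC=C[C@@]1(CC=C)[C@@H]([C@H](C)CO)CC[C@@H]1C | intermediate
6 | (1R,2R,3S)-1-[(2S)-1-iodopropan-2-yl]-2-(2-methoxyethenyl)-3-methyl-2-(prop-2-en-1-yl)cyclopentane (E/Z mixture) | COC=C[C@@]1(CC=C)[C@@H]([C@H](C)CI)CC[C@@H]1C | intermediate
7 | 3-methylbutan-2-one | CC(C)C(C)=O | starting material
8 | 3-methylbutan-2-one N,N-dimethylhydrazone | CC(C)C(C)=NN(C)C | intermediate
9 | lithiated hydrazone (aza-enolate of 8, lithiated at the methyl group) | [Li]CC(=NN(C)C)C(C)C | intermediate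
10 | alkylated hydrazone: N,N-dimethylhydrazone of (6R)-6-[(1R,2R,3S)-2-(2-methoxyethenyl)-3-methyl-2-(prop-2-en-1-yl)cyclopentyl]-2-methylheptan-3-one | COC=C[C@@]1(CC=C)[C@@H]([C@H](C)CCC(=NN(C)C)C(C)C)CC[C@@H]1C | intermediate
11 | 2-[(1R,2S,5R)-2-methyl-5-[(2R)-6-methyl-5-oxoheptan-2-yl]-1-(prop-2-en-1-yl)cyclopentyl]acetaldehyde | O=CC[C@@]1(CC=C)[C@@H]([C@H](C)CCC(=O)C(C)C)CC[C@@H]1C | intermediate
12 | methyl (2E)-4-[(1R,2S,5R)-2-methyl-5-[(2R)-6-methyl-5-oxoheptan-2-yl]-1-(prop-2-en-1-yl)cyclopentyl]but-2-enoate | COC(=O)/C=C/C[C@@]1(CC=C)[C@@H]([C@H](C)CCC(=O)C(C)C)CC[C@@H]1C | intermediate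
13 | diol: methyl (2E)-4-[(1S,2S,5R)-1-(2,3-dihydroxypropyl)-2-methyl-5-[(2R)-6-methyl-5-oxoheptan-2-yl]cyclopentyl]but-2-enoate (epimers at the carbinol) | COC(=O)/C=C/C[C@@]1(CC(O)CO)[C@@H]([C@H](C)CCC(=O)C(C)C)CC[C@@H]1C | intermediate
14 | methyl (2E)-4-[(1S,2S,5R)-2-methyl-5-[(2R)-6-methyl-5-oxoheptan-2-yl]-1-(2-oxoethyl)cyclopentyl]but-2-enoate | COC(=O)/C=C/C[C@@]1(CC=O)[C@@H]([C@H](C)CCC(=O)C(C)C)CC[C@@H]1C | intermediate
15 | methyl (1S,4R,5S,9S)-9-hydroxy-1-methyl-4-[(2R)-6-methyl-5-oxoheptan-2-yl]spiro[4.5]dec-7-ene-8-carboxylate (CNP0116894.1) | COC(=O)C1=CC[C@@]2(C[C@@H]1O)[C@@H]([C@H](C)CCC(=O)C(C)C)CC[C@@H]2C | target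

Total step count: 10. Longest linear sequence: 9 steps (steps 1–5 and 7–10; step 6 prepares the hydrazone fragment).

Steps most likely to fail

Step 10 (key step). What may go wrong: addition of the enolate to the wrong face of the formyl group, giving the C9 epimer, together with slow turnover of the ester-type acceptor. Fallback (sets out from 11, comes back at 15): the ring is closed on the aldehyde oxidation level under catalyst control instead. Wittig reaction of 11 with (triphenylphosphoranylidene)acetaldehyde should give enal F1. OsO4/NaIO4 cleavage of the allyl group, through diol F2, should give enal dialdehyde F3. Proline/imidazole co-catalysed intramolecular Morita–Baylis–Hillman cyclisation (enamine/iminium aminocatalysis, with the proline enantiomer chosen to match 9S) should give hydroxy enal F4. Oxidation with NaClO2/NaH2PO4/2-methylbut-2-ene should give acid F5, and Me3SiCHN2 in MeOH/toluene should give 15.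

Step 3. What may go wrong: attack of the π-allyl electrophile on the other face of the enamine, or on both faces, at the congested α-carbon, giving the 7a epimer. Fallback (sets out from 3, comes back at 14): the epimer is not discarded; the roles of its two arms are exchanged. It cannot close to a cis-fused lactol and is handled as the open hydroxy aldehyde F6. Wittig methoxymethylenation should give enol ether alcohol F7, Appel iodination iodide F8, alkylation of lithiated 8 the alkylated hydrazone F9, and aqueous acid keto aldehyde F10. In F10 the homologated formylmethyl arm already lies on the methyl face, so it is kept as the aldehyde arm. The allyl arm on the side-chain face is turned into the enoate arm by cross-metathesis with methyl acrylate (second-generation Hoveyda–Grubbs catalyst, CH2Cl2, 40 °C), which should give 14. Both epimers of the allylation thus converge on 14.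

Step 7. What may go wrong: slow SN2 displacement at the β-branched primary iodide, with competing E2 elimination by the basic aza-enolate. Fallback (sets out from 5, comes back at 11): the side chain is built by olefination instead of alkylation. Dess–Martin oxidation of 5 (NaHCO3 buffer) should give aldehyde F11, whose α-stereocentre must be kept away from base. Wittig reaction with 3-methyl-1-(triphenylphosphoranylidene)butan-2-one should give enone F12, conjugate reduction with [(Ph3P)CuH]6 should give ketone F13, and 1 M aq. HCl/THF should hydrolyse the enol ether to 11.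

Further compounds
F1 | step 10 | (2E)-4-[(1R,2S,5R)-2-methyl-5-[(2R)-6-methyl-5-oxoheptan-2-yl]-1-(prop-2-en-1-yl)cyclopentyl]but-2-enal | O=C/C=C/C[C@@]1(CC=C)[C@@H]([C@H](C)CCC(=O)C(C)C)CC[C@@H]1C
F2 | step 10 | diol from dihydroxylation of the allyl group of F1 (epimers at the carbinol) | O=C/C=C/C[C@@]1(CC(O)CO)[C@@H]([C@H](C)CCC(=O)C(C)C)CC[C@@H]1C
F3 | step 10 | (2E)-4-[(1S,2S,5R)-2-methyl-5-[(2R)-6-methyl-5-oxoheptan-2-yl]-1-(2-oxoethyl)cyclopentyl]but-2-enal | O=C/C=C/C[C@@]1(CC=O)[C@@H]([C@H](C)CCC(=O)C(C)C)CC[C@@H]1C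
F4 | step 10 | (1S,4R,5S,9S)-9-hydroxy-1-methyl-4-[(2R)-6-methyl-5-oxoheptan-2-yl]spiro[4.5]dec-7-ene-8-carbaldehyde | O=CC1=CC[C@@]2(C[C@@H]1O)[C@@H]([C@H](C)CCC(=O)C(C)C)CC[C@@H]2C
F5 | step 10 | (1S,4R,5S,9S)-9-hydroxy-1-methyl-4-[(2R)-6-methyl-5-oxoheptan-2-yl]spiro[4.5]dec-7-ene-8-carboxylic acid | OC(=O)C1=CC[C@@]2(C[C@@H]1O)[C@@H]([C@H](C)CCC(=O)C(C)C)CC[C@@H]2C
F6 | step 3 | (1S,2S,5R)-5-[(2S)-1-hydroxypropan-2-yl]-2-methyl-1-(prop-2-en-1-yl)cyclopentane-1-carbaldehyde | C=CC[C@@]1(C=O)[C@@H]([C@H](C)CO)CC[C@@H]1C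
F7 | step 3 | (2S)-2-[(1R,2S,3S)-2-(2-methoxyethenyl)-3-methyl-2-(prop-2-en-1-yl)cyclopentyl]propan-1-ol (E/Z mixture) | C=CC[C@@]1(C=COC)[C@@H]([C@H](C)CO)CC[C@@H]1C
F8 | step 3 | (1R,2S,3S)-1-[(2S)-1-iodopropan-2-yl]-2-(2-methoxyethenyl)-3-methyl-2-(prop-2-en-1-yl)cyclopentane (E/Z mixture) | C=CC[C@@]1(C=COC)[C@@H]([C@H](C)CI)CC[C@@H]1C
F9 | step 3 | N,N-dimethylhydrazone of (6R)-6-[(1R,2S,3S)-2-(2-methoxyethenyl)-3-methyl-2-(prop-2-en-1-yl)cyclopentyl]-2-methylheptan-3-one | C=CC[C@@]1(C=COC)[C@@H]([C@H](C)CCC(=NN(C)C)C(C)C)CC[C@@H]1C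
F10 | step 3 | 2-[(1S,2S,5R)-2-methyl-5-[(2R)-6-methyl-5-oxoheptan-2-yl]-1-(prop-2-en-1-yl)cyclopentyl]acetaldehyde | C=CC[C@@]1(CC=O)[C@@H]([C@H](C)CCC(=O)C(C)C)CC[C@@H]1C
F11 | step 7 | (2S)-2-[(1R,2R,3S)-2-(2-methoxyethenyl)-3-methyl-2-(prop-2-en-1-yl)cyclopentyl]propanal | COC=C[C@@]1(CC=C)[C@@H]([C@H](C)C=O)CC[C@@H]1C
F12 | step 7 | (4E,6R)-6-[(1R,2R,3S)-2-(2-methoxyethenyl)-3-methyl-2-(prop-2-en-1-yl)cyclopentyl]-2-methylhept-4-en-3-one | COC=C[C@@]1(CC=C)[C@@H]([C@H](C)/C=C/C(=O)C(C)C)CC[C@@H]1C
F13 | step 7 | (6R)-6-[(1R,2R,3S)-2-(2-methoxyethenyl)-3-methyl-2-(prop-2-en-1-yl)cyclopentyl]-2-methylheptan-3-one | COC=C[C@@]1(CC=C)[C@@H]([C@H](C)CCC(=O)C(C)C)CC[C@@H]1C
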